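The route reads ring C1–C8–C5–C6–C7 of the bicyclo[3.2.1]octenedione (C8 bridge ketone, C1/C5 bridgeheads, C6/C7 aryl-bearing carbons) as a trans-3,4-diarylcyclopentanone. That motif is the classical outcome of reductive β,β-coupling of two cinnamoyl-type acceptors followed by Dieckmann closure. Cutting C8–C5 and C7–C6 opens both carbocycles to one chain. In the forward direction, SmI2 joins the two aryl-bearing β-carbons of the acyclic enone–enoyl imide 10. The resulting ketone enolate then acylates itself across the new seven-membered ring and expels the chiral oxazolidinone that set the absolute configuration. In 10, C2 and C3 are CH2 groups and C4 is the enone carbonyl. The styryl arm and the C2 ketone are added later.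

Key step: step 5

Remark: skeletal atoms carry target numbers throughout the text: C1 (bridgehead between the two ketones), C2 (enone C=O), C3, C4 (styryl-bearing), C5 (bridgehead), C6 (3,5-dihydroxyphenyl-bearing), C7 (3,4-dihydroxyphenyl-bearing), C8 (bridge C=O). Systematic names in the list use their own numbering.
Assumption: the s-cis chelate model is taken to hold for the α-alkylated enoyl imide 10. The enantiomer of 8 that leads to 12 is used in step 4.

Step 1
Reactants: 1 triethyl phosphonoacetate; 2 methyl vinyl ketone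
Product: 3 ethyl 2-(diethoxyphosphoryl)-5-oxohexanoate (racemic)
Conditions: NaOEt (0.1 equiv), EtOH, 0 → 23 °C, 1 in excess
Reagents that add atoms: none
Why: Base-catalysed Michael addition of the stabilised phosphonoacetate carbanion to the unhindered vinyl ketone should stop at the mono-adduct when 1 is in excess, and the new stereocentre is racemic and is erased in step 2.

Step 2
Reactants: 3 ethyl 2-(diethoxyphosphoryl)-5-oxohexanoate; 4 3,4-dimethoxybenzaldehyde
Product: 5 ethyl (2E)-2-[(3,4-dimethoxyphenyl)methylidene]-5-oxohexanoate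
Conditions: NaH, THF, 0 → 23 °C
Reagents that add atoms: none
Why: Horner–Wadsworth–Emmons olefination by the α-alkylated phosphonoacetate anion, which NaH forms in preference to the ketone enolate, should give mainly the E-alkene with aryl trans to the ester.

Step 3
Reactants: 5 ethyl (2E)-2-[(3,4-dimethoxyphenyl)methylidene]-5-oxohexanoate; 6 3,5-dimethoxybenzaldehyde
Product: 7 (2E,6E)-7-(3,5-dimethoxyphenyl)-2-[(3,4-dimethoxyphenyl)methylidene]-5-oxohept-6-enoic acid
Conditions: NaOH (5 equiv), EtOH–H2O, 23 → 50 °C; then 1 M HCl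
Reagents that add atoms: sodium hydroxide, [Na+].[OH-]
Why: Claisen–Schmidt condensation under hydroxide occurs at the methyl group of the methyl ketone and dehydrates to the E-enone, while the same medium saponifies the ester to a carboxylate that also switches off the benzylidene unit as a Michael acceptor.

Step 4
Reactants: 7 (2E,6E)-7-(3,5-dimethoxyphenyl)-2-[(3,4-dimethoxyphenyl)methylidene]-5-oxohept-6-enoic acid; 8 4-benzyl-1,3-oxazolidin-2-one (the enantiomer that gives the required C7 configuration in step 5)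
Product: 10 4-benzyl-3-[(2E,6E)-7-(3,5-dimethoxyphenyl)-2-[(3,4-dimethoxyphenyl)methylidene]-5-oxohept-6-enoyl]-1,3-oxazolidin-2-one, via mixed pivalic anhydride 9 (not isolated)
Conditions: PivCl, Et3N, THF, −20 °C; then LiCl, 8, 23 °C
Reagents that add atoms: none
Why: N-acylation of the oxazolidinone through the mixed pivalic anhydride with LiCl activation is a standard route to N-enoyl imides and leaves both alkenes and the stereocentre of 8 untouched.

Step 5
Reactants: 10 4-benzyl-3-[(2E,6E)-7-(3,5-dimethoxyphenyl)-2-[(3,4-dimethoxyphenyl)methylidene]-5-oxohept-6-enoyl]-1,3-oxazolidin-2-one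
Product: 12 (1R,5R,6R,7R)-6-(3,4-dimethoxyphenyl)-7-(3,5-dimethoxyphenyl)bicyclo[3.2.1]octane-2,8-dione, via samarium cycloheptenolate 11 (not isolated)
Conditions: SmI2 (2.5 equiv, 0.1 M in THF, slow addition), t-BuOH (1.0 equiv), THF (0.005 M in 10), −78 → 0 °C; aq. NH4Cl
Reagents that add atoms: none
Why: Proposed new method: SmI2 transfers one electron to the aryl-conjugated enone of 10, the benzylic β-radical of the samarium-bound radical anion (future C6) adds to the β-carbon (future C7) of the samarium-chelated α-alkylcinnamoyl imide, a second electron gives the bis-enolate, and after t-BuOH has delivered one proton the mono-enolate tautomer 11, which is protonated at C1 and keeps the ketone enolate, attacks the imide carbonyl C8 through C5 and expels the oxazolidinone anion. The closest known reaction types are the cathodic or SmI2-induced hydrocoupling–Dieckmann cyclisation of cinnamic esters and N-cinnamoyl oxazolidinones to trans-3,4-diaryl-2-acylcyclopentanones and the auxiliary-controlled radical conjugate addition to lanthanide-chelated N-enoyl oxazolidinones, neither of which has been run between two different tethered acceptors or to a bridged product. The seven-membered ring closes 7-endo-trig at both acceptors, and the transannular acylation then closes the cyclopentanone 5-(enolexo)-exo-trig and the cyclohexanone 6-(enolendo)-exo-trig. C7 is set by the benzyl group of the auxiliary, which blocks one face of the s-cis chelated imide; C6 follows because the two aryl groups stay anti as the C6–C7 bond forms; C1 reacts as the epimer whose acyl group is trans to the C7 aryl group, since its only gauche contact is with the still long forming bond, so the C7 aryl ends endo and the C6 aryl exo; C5 can bond only on the face where C8 sits. β,β-Coupling is preferred over 6-exo attack at either α-carbon because it alone joins the carbons of highest spin density and acceptor coefficient and leaves both electrons next to carbonyl groups, and high dilution holds back dimerisation. Because C2 and C3 are CH2 groups, C1 is acidified by the imide alone, so the productive tautomer stays within reach by proton exchange, and the resonance-poor imide, the weakly nucleophilic oxazolidinone anion and the non-enolisable bridgeheads should keep the 1,3-diketone from reopening.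

Step 6
Reactants: 12 (1R,5R,6R,7R)-6-(3,4-dimethoxyphenyl)-7-(3,5-dimethoxyphenyl)bicyclo[3.2.1]octane-2,8-dione
Product: 13 (1R,5R,6R,7R)-6-(3,4-dimethoxyphenyl)-7-(3,5-dimethoxyphenyl)-8-oxobicyclo[3.2.1]oct-2-en-2-yl trifluoromethanesulfonate
Conditions: KHMDS, THF, −78 °C; then PhNTf2, −78 → 0 °C
Reagents that add atoms: N-phenylbis(trifluoromethanesulfonimide), O=S(=O)(N(c1ccccc1)S(=O)(=O)C(F)(F)F)C(F)(F)F
Why: Enol triflate formation by kinetic deprotonation and O-sulfonylation can occur only at C3, because every other α-carbon of the two ketones is a bridgehead that cannot enolise.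

Step 7
Reactants: 13 (1R,5R,6R,7R)-6-(3,4-dimethoxyphenyl)-7-(3,5-dimethoxyphenyl)-8-oxobicyclo[3.2.1]oct-2-en-2-yl trifluoromethanesulfonate; 14 3,4-dimethoxystyrene
Product: 15 (1R,5R,6R,7R)-6-(3,4-dimethoxyphenyl)-7-(3,5-dimethoxyphenyl)-2-[(E)-2-(3,4-dimethoxyphenyl)ethenyl]bicyclo[3.2.1]oct-2-en-8-one
Conditions: Pd(OAc)2 (5 mol %), PPh3 (15 mol %), Et3N, DMF, 70 °C
Reagents that add atoms: none
Why: Mizoroki–Heck coupling (oxidative addition of the enol triflate to zerovalent palladium, syn-insertion at the CH2 terminus of the styrene, syn-β-hydride elimination) should give the E-configured 1,3-diene and leave the non-enolisable ketone alone.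

Step 8
Reactants: 15 (1R,5R,6R,7R)-6-(3,4-dimethoxyphenyl)-7-(3,5-dimethoxyphenyl)-2-[(E)-2-(3,4-dimethoxyphenyl)ethenyl]bicyclo[3.2.1]oct-2-en-8-one
Product: 16 (1R,5R,6R,7R)-6-(3,4-dihydroxyphenyl)-7-(3,5-dihydroxyphenyl)-2-[(E)-2-(3,4-dihydroxyphenyl)ethenyl]bicyclo[3.2.1]oct-2-en-8-one
Conditions: BBr3 (12 equiv), CH2Cl2, −78 → 0 °C; then H2O
Reagents that add atoms: none
Why: Lewis-acid aryl methyl ether cleavage is placed here because 15 holds only an isolated bridge ketone, so no 1,3-diketone leaving group is present that could let the C1–C7 bond ionise.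

Step 9
Reactants: 16 (1R,5R,6R,7R)-6-(3,4-dihydroxyphenyl)-7-(3,5-dihydroxyphenyl)-2-[(E)-2-(3,4-dihydroxyphenyl)ethenyl]bicyclo[3.2.1]oct-2-en-8-one
Product: 17 the hexakis(tert-butyldimethylsilyl) ether of 16, (1R,5R,6R,7R)
Conditions: TBSCl, imidazole, DMF, 23 °C
Reagents that add atoms: tert-butyldimethylsilyl chloride, CC(C)(C)[Si](C)(C)Cl
Why: Imidazole-promoted silyl ether formation masks all six phenols against the oxidant of step 10 with groups that later leave under near-neutral conditions.

Step 10
Reactants: 17 the hexakis(tert-butyldimethylsilyl) ether of 16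
Product: 18 hexakis-O-(tert-butyldimethylsilyl)jezonodione, (1S,5R,6R,7R)
Conditions: Rh2(cap)4 (1 mol %), t-BuOOH (70 % in H2O), 1,2-dichloroethane, 40 °C
Reagents that add atoms: tert-butyl hydroperoxide, CC(C)(C)OO
Why: Radical allylic oxidation of the only allylic CH2 group (C2), the reaction type used for the C7 oxidation of Δ5-steroids, should give the cross-conjugated dienone because the other allylic position, C5, is a bridgehead whose radical gains no allylic stabilisation.

Step 11
Reactants: 18 hexakis-O-(tert-butyldimethylsilyl)jezonodione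
Product: 19 jezonodione, (1S,5R,6R,7R)-7-(3,4-dihydroxyphenyl)-6-(3,5-dihydroxyphenyl)-4-[(E)-2-(3,4-dihydroxyphenyl)ethenyl]bicyclo[3.2.1]oct-3-ene-2,8-dione
Conditions: Et3N·3HF, THF, 0 → 23 °C, argon
Reagents that add atoms: none
Why: Fluoride-driven Si–O cleavage with the weakly acidic amine–HF complex frees the six phenols without free phenoxide or strong acid, either of which could open the C1–C7 bond, and it touches no stereocentre.

Compound list
1 | triethyl phosphonoacetate | CCOC(=O)CP(=O)(OCC)OCC | starting material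
2 | methyl vinyl ketone | CC(=O)C=C | starting material
3 | ethyl 2-(diethoxyphosphoryl)-5-oxohexanoate (racemic) | CCOC(=O)C(CCC(C)=O)P(=O)(OCC)OCC | intermediate
4 | 3,4-dimethoxybenzaldehyde | COc1ccc(C=O)cc1OC | starting material
5 | ethyl (2E)-2-[(3,4-dimethoxyphenyl)methylidene]-5-oxohexanoate | CCOC(=O)/C(CCC(C)=O)=C/c1ccc(OC)c(OC)c1 | intermediate
6 | 3,5-dimethoxybenzaldehyde | COc1cc(C=O)cc(OC)c1 | starting material
7 | (2E,6E)-7-(3,5-dimethoxyphenyl)-2-[(3,4-dimethoxyphenyl)methylidene]-5-oxohept-6-enoic acid | COc1cc(OC)cc(/C=C/C(=O)CC/C(=C\c2ccc(OC)c(OC)c2)C(=O)O)c1 | intermediate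
8 | 4-benzyl-1,3-oxazolidin-2-one (one enantiomer; configuration of the auxiliary not encoded in the SMILES of 8, 10, 11 and F1) | O=C1NC(Cc2ccccc2)CO1 | starting material
9 | mixed anhydride of 7 with pivalic acid | COc1cc(OC)cc(/C=C/C(=O)CC/C(=C\c2ccc(OC)c(OC)c2)C(=O)OC(=O)C(C)(C)C)c1 | intermediate
10 | 4-benzyl-3-[(2E,6E)-7-(3,5-dimethoxyphenyl)-2-[(3,4-dimethoxyphenyl)methylidene]-5-oxohept-6-enoyl]-1,3-oxazolidin-2-one | COc1cc(OC)cc(/C=C/C(=O)CC/C(=C\c2ccc(OC)c(OC)c2)C(=O)N2C(Cc3ccccc3)COC2=O)c1 | intermediate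
11 | samarium enolate (drawn as the free enolate) of the cycloheptanone imide: 2-(3,4-dimethoxyphenyl)-3-(3,5-dimethoxyphenyl)-5-oxidocyclohept-4-ene-1-carbonyl oxazolidinone, 1,2-trans and 2,3-trans | C1CC([O-])=C[C@H](c2cc(OC)cc(OC)c2)[C@@H](c2ccc(OC)c(OC)c2)[C@@H]1C(=O)N1C(Cc2ccccc2)COC1=O | intermediate
12 | (1R,5R,6R,7R)-6-(3,4-dimethoxyphenyl)-7-(3,5-dimethoxyphenyl)bicyclo[3.2.1]octane-2,8-dione (6-aryl endo, 7-aryl exo) | C1CC(=O)[C@@H]2C(=O)[C@H]1[C@H](c1ccc(OC)c(OC)c1)[C@H]2c1cc(OC)cc(OC)c1 | intermediate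
13 | (1R,5R,6R,7R)-6-(3,4-dimethoxyphenyl)-7-(3,5-dimethoxyphenyl)-8-oxobicyclo[3.2.1]oct-2-en-2-yl trifluoromethanesulfonate | C1C=C(OS(=O)(=O)C(F)(F)F)[C@@H]2C(=O)[C@H]1[C@H](c1ccc(OC)c(OC)c1)[C@H]2c1cc(OC)cc(OC)c1 | intermediate
14 | 3,4-dimethoxystyrene | C=Cc1ccc(OC)c(OC)c1 | starting material
15 | (1R,5R,6R,7R)-6-(3,4-dimethoxyphenyl)-7-(3,5-dimethoxyphenyl)-2-[(E)-2-(3,4-dimethoxyphenyl)ethenyl]bicyclo[3.2.1]oct-2-en-8-one | C1C=C(/C=C/c2ccc(OC)c(OC)c2)[C@@H]2C(=O)[C@H]1[C@H](c1ccc(OC)c(OC)c1)[C@H]2c1cc(OC)cc(OC)c1 | intermediate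
16 | (1R,5R,6R,7R)-6-(3,4-dihydroxyphenyl)-7-(3,5-dihydroxyphenyl)-2-[(E)-2-(3,4-dihydroxyphenyl)ethenyl]bicyclo[3.2.1]oct-2-en-8-one | C1C=C(/C=C/c2ccc(O)c(O)c2)[C@@H]2C(=O)[C@H]1[C@H](c1ccc(O)c(O)c1)[C@H]2c1cc(O)cc(O)c1 | intermediate
17 | hexakis(tert-butyldimethylsilyl) ether of 16 | C1C=C(/C=C/c2ccc(O[Si](C)(C)C(C)(C)C)c(O[Si](C)(C)C(C)(C)C)c2)[C@@H]2C(=O)[C@H]1[C@H](c1ccc(O[Si](C)(C)C(C)(C)C)c(O[Si](C)(C)C(C)(C)C)c1)[C@H]2c1cc(O[Si](C)(C)C(C)(C)C)cc(O[Si](C)(C)C(C)(C)C)c1 | intermediate
18 | hexakis-O-(tert-butyldimethylsilyl)jezonodione, (1S,5R,6R,7R) | O=C1C=C(/C=C/c2ccc(O[Si](C)(C)C(C)(C)C)c(O[Si](C)(C)C(C)(C)C)c2)[C@@H]2C(=O)[C@H]1[C@H](c1ccc(O[Si](C)(C)C(C)(C)C)c(O[Si](C)(C)C(C)(C)C)c1)[C@H]2c1cc(O[Si](C)(C)C(C)(C)C)cc(O[Si](C)(C)C(C)(C)C)c1 | intermediate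
19 | jezonodione, (1S,5R,6R,7R) | O=C1C=C(/C=C/c2ccc(O)c(O)c2)[C@@H]2C(=O)[C@H]1[C@H](c1ccc(O)c(O)c1)[C@H]2c1cc(O)cc(O)c1 | target

Total step count: 11. Longest linear sequence: 11 steps (steps 1 to 11).

Steps most likely to fail

Step 5. The radical anion may be protonated or may couple with a second molecule before the seven-membered ring closes. The twisted α-alkyl enoyl imide may give a weak facial bias, or the diketone may reopen by retro-Claisen attack.
- The fallback sets out from 10 (auxiliary of the sense that gives F1) and returns at 12.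
- Visible-light triplet sensitisation (Ir[dF(CF3)ppy]2(dtbbpy)PF6, blue LED, MeCN) should bring about the intramolecular [2+2] photocycloaddition of the two styrene-type alkenes, a 1,6-diene that obeys the rule of five. It should give the cis-fused bicyclo[3.2.0]heptan-2-one photoadduct F1, in which C6 and C7 are already joined and the aryl groups are trans.
- SmI2 in THF with t-BuOH then cleaves the strained cyclobutane bond that lies between the ketone and the imide (a 1,4-dicarbonyl array). The same ketone enolate closes by Dieckmann acylation to 12.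

Step 10. Hydrogen abstraction may occur at the benzylic C6–H or C7–H, the delocalised radical may be trapped at the wrong terminus, or the diene may be over-oxidised.
- The fallback sets out from 17 and returns at 18.
- A Schenck ene reaction with singlet oxygen (O2, tetraphenylporphyrin, light, CH2Cl2, −78 °C) takes the only allylic hydrogen, at C2, on the face syn to C8. It gives the tertiary allylic hydroperoxide F2, with oxygen on C4 and the alkene moved to C2=C3.
- PPh3 reduces F2 to the tertiary allylic alcohol F3.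
- Babler–Dauben oxidative transposition with PCC carries the oxygen to C2 and gives 18.

Step 11. Transient phenoxide may open the skeleton by retro-Michael cleavage, the catechols may oxidise in air during work-up, or silyl removal may be incomplete.
- The fallback sets out from 16 and returns at 19.
- Peracetylation (Ac2O, pyridine) gives the hexaacetate F4.
- The allylic oxidation of step 10 gives the hexaacetate dienone F5.
- Enzyme-catalysed alcoholysis (immobilised Candida antarctica lipase B, n-BuOH, methyl tert-butyl ether) removes the acetates at neutral pH to give 19.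

Further compounds
F1 | step 5 | cis-fused bicyclo[3.2.0]heptan-2-one photoadduct (imide on the ring-fusion carbon, 3,4-dimethoxyphenyl cis to the ring CH2, 3,5-dimethoxyphenyl trans to it) | O=C1CC[C@]2(C(=O)N3C(Cc4ccccc4)COC3=O)[C@H](c3ccc(OC)c(OC)c3)[C@@H](c3cc(OC)cc(OC)c3)[C@H]12
F2 | step 10 | tertiary allylic hydroperoxide (OOH on C4 syn to C8, alkene C2=C3), hexa-TBS ether | C1=C[C@@](OO)(/C=C/c2ccc(O[Si](C)(C)C(C)(C)C)c(O[Si](C)(C)C(C)(C)C)c2)[C@@H]2C(=O)[C@H]1[C@H](c1ccc(O[Si](C)(C)C(C)(C)C)c(O[Si](C)(C)C(C)(C)C)c1)[C@H]2c1cc(O[Si](C)(C)C(C)(C)C)cc(O[Si](C)(C)C(C)(C)C)c1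
F3 | step 10 | tertiary allylic alcohol (OH on C4 syn to C8, alkene C2=C3), hexa-TBS ether | C1=C[C@@](O)(/C=C/c2ccc(O[Si](C)(C)C(C)(C)C)c(O[Si](C)(C)C(C)(C)C)c2)[C@@H]2C(=O)[C@H]1[C@H](c1ccc(O[Si](C)(C)C(C)(C)C)c(O[Si](C)(C)C(C)(C)C)c1)[C@H]2c1cc(O[Si](C)(C)C(C)(C)C)cc(O[Si](C)(C)C(C)(C)C)c1
F4 | step 11 | hexaacetate of 16 | C1C=C(/C=C/c2ccc(OC(C)=O)c(OC(C)=O)c2)[C@@H]2C(=O)[C@H]1[C@H](c1ccc(OC(C)=O)c(OC(C)=O)c1)[C@H]2c1cc(OC(C)=O)cc(OC(C)=O)c1
F5 | step 11 | jezonodione hexaacetate | O=C1C=C(/C=C/c2ccc(OC(C)=O)c(OC(C)=O)c2)[C@@H]2C(=O)[C@H]1[C@H](c1ccc(OC(C)=O)c(OC(C)=O)c1)[C@H]2c1cc(OC(C)=O)cc(OC(C)=O)c1
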